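**Retrosynthetic overview**

1. [12]-Gingerdione ⇐ 3-[2-(4-benzyloxy-3-methoxyphenyl)ethyl]-5-undecylisoxazole. The C3/C5 1,3-diketone is carried as the isoxazole ring (O1–N2–C3–C4–C5) and the phenol as its benzyl ether; one hydrogenolysis followed by acid hydrolysis unmasks both.
2. Key disconnection: the C9–C10 CH2–CH2 bond of the hexadecane-3,5-dione chain (C4'–C5' of the undecyl group) ⇐ two N-hydroxyphthalimide esters, an isoxazolylpentanoate and octanoate, joined by nickel-electrocatalytic doubly decarboxylative coupling.
3. Enabling feature: C9 and C10 are unfunctionalised primary sp3 carbons of the C6–C16 polymethylene chain, so each can carry a carboxyl group as a traceless radical precursor. The four CH2 groups C6–C9 come intact from hept-6-ynoate, and the aromatic isoxazole leaves no acidic C4–H2, no chelating site and no enol that could attack the active ester.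
4. Isoxazolylpentanoic acid ⇐ nitrile oxide (from the 3-arylpropanal oxime) + methyl hept-6-ynoate by [3+2] cycloaddition; the aldehyde ⇐ Heck reaction of the aryl bromide with allyl alcohol.
5. Ring order: the isoxazole is the only ring formed (step 3) and is opened again in the last step; the arene is bought.

Key step: step 7

Remark on the chemistry: the target has no stereocentre and no stereogenic double bond, so no stereocontrol is needed; it is a keto–enol mixture and is drawn as the diketone.

**Step 1**
Reactants: 1 1-(benzyloxy)-4-bromo-2-methoxybenzene; 2 allyl alcohol (prop-2-en-1-ol)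
Product: 3 3-[4-(benzyloxy)-3-methoxyphenyl]propanal
Conditions: Pd(OAc)2 (cat.), Bu4NCl, NaHCO3, DMF, 80 °C
Reagents that add atoms: none
Why: In this ligand-free Heck reaction the aryl-palladium species should add to the terminal alkene carbon and β-hydride elimination toward the carbinol carbon should give the enol, which tautomerises to the saturated 3-arylpropanal while the benzyl ether stays inert.

**Step 2**
Reactants: 3 3-[4-(benzyloxy)-3-methoxyphenyl]propanal
Product: 4 3-[4-(benzyloxy)-3-methoxyphenyl]propanal oxime (E/Z mixture; E isomer drawn)
Conditions: NH2OH·HCl, NaOAc, EtOH/H2O, rt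
Reagents that add atoms: hydroxylamine hydrochloride, NO.Cl
Why: Oxime condensation of an unhindered aldehyde under acetate buffering should be fast and clean, and the E/Z mixture is of no consequence because both isomers lead to the same nitrile oxide.

**Step 3**
Reactants: 4 3-[4-(benzyloxy)-3-methoxyphenyl]propanal oxime; 5 methyl hept-6-ynoate
Product: 8 methyl 5-{3-[2-(4-benzyloxy-3-methoxyphenyl)ethyl]isoxazol-5-yl}pentanoate, via hydroximoyl chloride 6 (not isolated), via nitrile oxide 7 (not isolated)
Conditions: NCS, DMF, rt; then 5 (1.5 equiv), Et3N (slow addition), CH2Cl2, 0 °C to rt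
Reagents that add atoms: none
Why: Chlorination of the aldoxime and slow base-induced 1,3-elimination should generate the nitrile oxide at low stationary concentration, and its Huisgen 1,3-dipolar cycloaddition (concerted [3+2]) with the terminal alkyne should place oxygen on the substituted alkyne carbon and give the 3,5-disubstituted isoxazole regioselectively.

**Step 4**
Reactants: 8 methyl 5-{3-[2-(4-benzyloxy-3-methoxyphenyl)ethyl]isoxazol-5-yl}pentanoate
Product: 9 5-{3-[2-(4-benzyloxy-3-methoxyphenyl)ethyl]isoxazol-5-yl}pentanoic acid
Conditions: LiOH·H2O, THF/MeOH/H2O, rt; then 1 M HCl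
Reagents that add atoms: lithium hydroxide, [Li+].[OH-]
Why: Saponification of an unhindered methyl ester should proceed at room temperature, and a 3,5-disubstituted isoxazole, which has no C3–H, is not opened by hydroxide under these conditions.

**Step 5**
Reactants: 9 5-{3-[2-(4-benzyloxy-3-methoxyphenyl)ethyl]isoxazol-5-yl}pentanoic acid
Product: 10 1,3-dioxoisoindolin-2-yl 5-{3-[2-(4-benzyloxy-3-methoxyphenyl)ethyl]isoxazol-5-yl}pentanoate
Conditions: N-hydroxyphthalimide, DIC, DMAP (cat.), CH2Cl2, rt
Reagents that add atoms: N-hydroxyphthalimide, O=C1c2ccccc2C(=O)N1O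
Why: Carbodiimide (Steglich-type) esterification of a primary alkanoic acid with N-hydroxyphthalimide is a standard way to make the redox-active ester, and the molecule holds no other nucleophile.

**Step 6**
Reactants: 11 octanoic acid
Product: 12 1,3-dioxoisoindolin-2-yl octanoate
Conditions: N-hydroxyphthalimide, DIC, DMAP (cat.), CH2Cl2, rt
Reagents that add atoms: N-hydroxyphthalimide, O=C1c2ccccc2C(=O)N1O
Why: The same carbodiimide (Steglich-type) esterification should turn the cheap fatty acid into its redox-active ester, which is needed in excess in the next step.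

**Step 7**
Reactants: 10 1,3-dioxoisoindolin-2-yl 5-{3-[2-(4-benzyloxy-3-methoxyphenyl)ethyl]isoxazol-5-yl}pentanoate; 12 1,3-dioxoisoindolin-2-yl octanoate (3 equiv)
Product: 13 3-[2-(4-benzyloxy-3-methoxyphenyl)ethyl]-5-undecylisoxazole
Conditions: NiCl2·6H2O (20 mol %), 2,2':6',2''-terpyridine (20 mol %), AgNO3 (0.3 equiv), NaI, DMF, Mg(+)/RVC(−), undivided cell, constant current, rt
Reagents that add atoms: none
Why: Cathodically generated low-valent Ni(terpyridine) should transfer an electron to each N-acyloxyphthalimide, whose radical anion fragments to phthalimide anion, CO2 and a primary alkyl radical (heptyl from 12, 4-(isoxazol-5-yl)butyl from 10); capture of the two radicals at nickel and reductive elimination from the dialkylnickel(III) species forms the CH2–CH2 bond, while the sacrificial Mg anode supplies the electrons and silver deposited on the cathode suppresses direct, unproductive ester reduction. The closest known reaction type is the nickel-electrocatalysed doubly decarboxylative C(sp3)–C(sp3) cross-coupling of two redox-active esters, a reductive counterpart of the mixed Kolbe coupling that is known for primary–primary pairs. No ring is closed and no stereocentre is formed. The step needs cross-coupling over homocoupling, which the threefold excess of the cheap ester 12 should secure statistically (its homodimer is a non-polar hydrocarbon removable by chromatography), and it needs reduction of the two phthalimide N–O bonds in preference to the isoxazole N–O bond, which the aromatic 3,5-dialkylisoxazole should secure because it is reduced only at far more negative potential. The isoxazole also removes the acidic, metal-chelating and self-acylating 1,3-diketone from the substrate and the benzyl ether removes the phenolic proton, so neither should interfere with the alkylnickel intermediates.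

**Step 8**
Reactants: 13 3-[2-(4-benzyloxy-3-methoxyphenyl)ethyl]-5-undecylisoxazole
Product: 15 [12]-gingerdione [1-(4-hydroxy-3-methoxyphenyl)hexadecane-3,5-dione], via enaminone 14 (not isolated)
Conditions: H2 (1 atm), 10% Pd/C, EtOH, rt; then 1 M HCl, THF, rt
Reagents that add atoms: water, O
Why: Catalytic hydrogenolysis should cleave the weak isoxazole N–O bond and the benzylic C–O bond in the same operation, and acid hydrolysis of the resulting vinylogous amide (enaminone) should release the 1,3-diketone, the aliphatic ketones and the arene being inert to Pd/C at 1 atm.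

**Compound list**

1 | 1-(benzyloxy)-4-bromo-2-methoxybenzene | COc1cc(Br)ccc1OCc1ccccc1 | starting material
2 | allyl alcohol (prop-2-en-1-ol) | C=CCO | starting material
3 | 3-[4-(benzyloxy)-3-methoxyphenyl]propanal | O=CCCc1ccc(OCc2ccccc2)c(OC)c1 | intermediate
4 | 3-[4-(benzyloxy)-3-methoxyphenyl]propanal oxime (E/Z mixture; E isomer drawn) | O/N=C/CCc1ccc(OCc2ccccc2)c(OC)c1 | intermediate
5 | methyl hept-6-ynoate | COC(=O)CCCCC#C | starting material
6 | (Z)-3-[4-(benzyloxy)-3-methoxyphenyl]-N-hydroxypropanimidoyl chloride (hydroximoyl chloride) | O/N=C(\Cl)CCc1ccc(OCc2ccccc2)c(OC)c1 | intermediate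
7 | 3-[4-(benzyloxy)-3-methoxyphenyl]propanenitrile oxide | [O-][N+]#CCCc1ccc(OCc2ccccc2)c(OC)c1 | intermediate
8 | methyl 5-{3-[2-(4-benzyloxy-3-methoxyphenyl)ethyl]isoxazol-5-yl}pentanoate | COC(=O)CCCCc1cc(CCc2ccc(OCc3ccccc3)c(OC)c2)no1 | intermediate
9 | 5-{3-[2-(4-benzyloxy-3-methoxyphenyl)ethyl]isoxazol-5-yl}pentanoic acid | OC(=O)CCCCc1cc(CCc2ccc(OCc3ccccc3)c(OC)c2)no1 | intermediate
10 | 1,3-dioxoisoindolin-2-yl 5-{3-[2-(4-benzyloxy-3-methoxyphenyl)ethyl]isoxazol-5-yl}pentanoate | O=C(CCCCc1cc(CCc2ccc(OCc3ccccc3)c(OC)c2)no1)ON1C(=O)c2ccccc2C1=O | intermediate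
11 | octanoic acid | CCCCCCCC(=O)O | starting material
12 | 1,3-dioxoisoindolin-2-yl octanoate | CCCCCCCC(=O)ON1C(=O)c2ccccc2C1=O | intermediate
13 | 3-[2-(4-benzyloxy-3-methoxyphenyl)ethyl]-5-undecylisoxazole | CCCCCCCCCCCc1cc(CCc2ccc(OCc3ccccc3)c(OC)c2)no1 | intermediate
14 | (Z)-3-amino-1-(4-hydroxy-3-methoxyphenyl)hexadec-3-en-5-one (enaminone) | CCCCCCCCCCCC(=O)/C=C(\N)CCc1ccc(O)c(OC)c1 | intermediate
15 | [12]-gingerdione, 1-(4-hydroxy-3-methoxyphenyl)hexadecane-3,5-dione | CCCCCCCCCCCC(=O)CC(=O)CCc1ccc(O)c(OC)c1 | target

**Step count**

Total steps: 8. Longest linear sequence: 7 (steps 1, 2, 3, 4, 5, 7, 8); step 6 is a one-step side branch.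

**Steps most likely to fail, with fallbacks**

Step 7. The cross-coupling may be eroded by statistical homocoupling, by premature reduction of the alkyl radicals to alkanes, or by unproductive cathodic consumption of the active ester. The fallback sets out from 10 and replaces the reductive union of two electrophiles by a redox-neutral nickel-catalysed decarboxylative Negishi alkyl–alkyl coupling. Diheptylzinc F1 would be generated from heptylmagnesium bromide and ZnCl2 (0.5 equiv) in THF and combined with 10 under NiCl2·glyme and 4,4'-di-tert-butyl-2,2'-bipyridine in THF/DMF at rt. Transmetalation of one heptyl group to nickel, single-electron reduction and decarboxylation of 10, radical capture and reductive elimination should form the same CH2–CH2 bond. Neither the isoxazole nor the benzyl ether reacts with a dialkylzinc, and the route is rejoined at 13.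

Step 8. The debenzylation may stall through inhibition of the catalyst by the nitrogen-containing ring-opened product, or the enaminone may be over-reduced on prolonged hydrogenation. The fallback sets out from 13 and separates the two events. Iron powder and NH4Cl in EtOH/H2O at reflux should cleave only the N–O bond to give (Z)-3-amino-1-[4-(benzyloxy)-3-methoxyphenyl]hexadec-3-en-5-one F2. Hydrolysis with 1 M HCl in THF should then give 1-[4-(benzyloxy)-3-methoxyphenyl]hexadecane-3,5-dione F3. Hydrogenolysis of F3 (H2, Pd/C, EtOAc, rt), now free of nitrogen, should remove the benzyl group and rejoin the route at 15.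

Step 1. Oxidative addition into the electron-rich aryl bromide may be slow, palladium chain-walking may give regioisomeric carbonyl products, and the aldehyde may self-condense under hot basic conditions. The fallback sets out from 1 and fixes the regiochemistry with a masked aldehyde. Negishi coupling of 1 with commercial [2-(1,3-dioxolan-2-yl)ethyl]zinc bromide (Br[Zn]CCC1OCCO1; Pd(OAc)2, SPhos, THF, 50 °C) should give 2-{2-[4-(benzyloxy)-3-methoxyphenyl]ethyl}-1,3-dioxolane F4. Acetal hydrolysis (1 M HCl, THF, rt) should then release the aldehyde and rejoin the route at 3.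

**Further compounds**

F1 | step 7 | diheptylzinc | CCCCCCC[Zn]CCCCCCC
F2 | step 8 | (Z)-3-amino-1-[4-(benzyloxy)-3-methoxyphenyl]hexadec-3-en-5-one | CCCCCCCCCCCC(=O)/C=C(\N)CCc1ccc(OCc2ccccc2)c(OC)c1
F3 | step 8 | 1-[4-(benzyloxy)-3-methoxyphenyl]hexadecane-3,5-dione | CCCCCCCCCCCC(=O)CC(=O)CCc1ccc(OCc2ccccc2)c(OC)c1
F4 | step 1 | 2-{2-[4-(benzyloxy)-3-methoxyphenyl]ethyl}-1,3-dioxolane | COc1cc(CCC2OCCO2)ccc1OCc1ccccc1
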